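**Plan**

- Retrosynthesis: the C15 ketone of target 6 is taken back to the 15S allylic alcohol of prostaglandin F2α (5), and the cis-9α,11α-diol of 5 to the O–O bridge of the endoperoxide prostaglandin H2 (4).
- In 4 the bonds C8–C12, C9–O, C11–O and C15–O are cut together, which leaves arachidonic acid (1) and two molecules of dioxygen (2).
- Enabling feature: a cyclopentane C8–C12 with cis oxygens on C9 and C11, trans side chains on C8 and C12 and an oxygen on allylic C15 corresponds to a (5Z,8Z,11Z,14Z) skipped tetraene plus two O2.
- Forward: in one enzymatic step the 1,2-dioxolane closes first (C11–O, then C9–O), the cyclopentane second (C8–C12), and C15–O forms last; the O–O bond is then reduced and the allylic C15 alcohol dehydrogenated.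
- Stereochemistry: 8R, 9S, 11R, 12R, the transient 15S centre and the 13E alkene come from the synthase active site in step 1; the 5Z alkene is carried over from 1; no later step touches a ring C–O or C–C bond.

Key step: step 1

Remark: the synthase is bought as the purified ovine enzyme and counts as a catalyst, not a numbered compound; the route is meant for milligram amounts, and α denotes the lower face of the cyclopentane in the usual prostanoid drawing.

**Step 1**
Reactants: 1 arachidonic acid ((5Z,8Z,11Z,14Z)-icosa-5,8,11,14-tetraenoic acid); 2 dioxygen (two molecules)
Product: 4 prostaglandin H2 (9α,11α-epidioxy-15S-hydroxyprosta-5Z,13E-dienoic acid), via prostaglandin G2 3 (not isolated)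
Conditions: ovine prostaglandin-endoperoxide synthase 1 (added in portions), hematin (C34H33FeN4O5, trivalent iron, 1 µM), hydroquinone (0.5 mM), 1 (0.1 mM), O2-saturated 0.1 M Tris-HCl pH 8.0, 25 °C, 2 min; then Et2O, citric acid to pH 3.5, 0 °C; MgSO4; SiO2, Et2O/hexane, −20 °C; kept as a cold solution and used at once
Reagents that add atoms: dioxygen, O=O
Why: The heme peroxidase site, primed by a trace of hydroperoxide, oxidizes Tyr-385 to a tyrosyl radical that removes the 13-pro-S hydrogen of 1; the C11–C15 pentadienyl radical takes up the first O2 at C11, the 11-peroxyl radical closes the 1,2-dioxolane by 5-exo-trig attack on C9 of the 8,9-alkene, the resulting C8 radical closes the cyclopentane by 5-exo-trig attack on C12 of the 12,14-diene, and the C13–C15 allyl radical takes up the second O2 at C15 and recovers a hydrogen atom from Tyr-385 to give hydroperoxide 3. The peroxidase site then reduces the 15-hydroperoxide of 3 to the alcohol of 4 at the expense of hydroquinone, leaving the endoperoxide intact. The closest non-enzymatic reaction type is the peroxyl-radical 5-exo cyclization cascade of skipped-polyene hydroperoxides in autoxidation; this is its protein-controlled native version, with 1 as the natural substrate. C11 (R) is set by delivery of O2 to the face of the pentadienyl radical opposite the abstracted hydrogen; C9 (S) by the face of the 8Z alkene that the active site presents to the peroxyl radical, the cis-3,5-disubstituted dioxolane being the only one able to bridge; C8 and C12 (R,R, side chains trans) by the extended L-shaped conformation in which the hydrophobic channel holds both chains when C8–C12 forms; and C15 (S) by oxygen access to one face only of the transoid allyl radical, which also fixes the 13E alkene. The step needs hydrogen abstraction at C13 rather than C7 or C10 and trans rather than cis ring substitution; both are secured by the skipped tetraene and the C1 carboxylate of 1, which anchors at Arg-120 and places only C13 beneath the tyrosyl radical.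

**Step 2**
Reactants: 4 prostaglandin H2
Product: 5 prostaglandin F2α (9α,11α,15S-trihydroxyprosta-5Z,13E-dienoic acid)
Conditions: PPh3 (1.5 equiv), Et2O, −20 to 0 °C, 20 min; H2O, 0 to 20 °C; extraction into aq NaHCO3, then citric acid to pH 3.5, EtOAc
Reagents that add atoms: none
Why: Triphenylphosphine reduction of a dialkyl peroxide: the phosphine inserts into the weak O–O bond to give a cyclic dialkoxyphosphorane whose hydrolysis releases the cis-9α,11α-diol and Ph3P=O without breaking either C–O bond, so C9 and C11 keep the configuration set in step 1, while the alkenes, the allylic alcohol and the acid are inert to the phosphine.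

**Step 3**
Reactants: 5 prostaglandin F2α
Product: 6 15-keto-prostaglandin F2α (9α,11α-dihydroxy-15-oxoprosta-5Z,13E-dienoic acid; (Z)-7-[(1R,2R,3R,5S)-3,5-dihydroxy-2-[(E)-3-oxooct-1-enyl]cyclopentyl]hept-5-enoic acid)
Conditions: DDQ (1.2 equiv), 1,4-dioxane, 40 °C, N2, dark; filtration; SiO2 (EtOAc/hexane/AcOH)
Reagents that add atoms: none
Why: DDQ dehydrogenation of an allylic alcohol: hydride is abstracted only from C15–H, which is activated by the adjacent 13E alkene, whereas the saturated carbinols at C9 and C11 cannot stabilise the developing positive charge, so the enone should form without protection; no stereocentre is created, the C15 centre is removed on purpose, and the non-basic medium leaves C12 (γ to the new enone) and the 5Z alkene untouched.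

**Compound list**

1 | arachidonic acid, (5Z,8Z,11Z,14Z)-icosa-5,8,11,14-tetraenoic acid | CCCCC/C=C\C/C=C\C/C=C\C/C=C\CCCC(=O)O | starting material
2 | dioxygen | O=O | starting material
3 | prostaglandin G2, (8R,9S,11R,12R,15S)-9α,11α-epidioxy-15-hydroperoxyprosta-5Z,13E-dienoic acid | CCCCC[C@H](OO)/C=C/[C@@H]1[C@@H](C/C=C\CCCC(=O)O)[C@@H]2C[C@H]1OO2 | intermediate
4 | prostaglandin H2, (8R,9S,11R,12R,15S)-9α,11α-epidioxy-15-hydroxyprosta-5Z,13E-dienoic acid | CCCCC[C@H](O)/C=C/[C@@H]1[C@@H](C/C=C\CCCC(=O)O)[C@@H]2C[C@H]1OO2 | intermediate
5 | prostaglandin F2α, (8R,9S,11R,12R,15S)-9α,11α,15-trihydroxyprosta-5Z,13E-dienoic acid | CCCCC[C@H](O)/C=C/[C@@H]1[C@@H](C/C=C\CCCC(=O)O)[C@@H](O)C[C@H]1O | intermediate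
6 | 15-keto-prostaglandin F2α, (8R,9S,11R,12R)-9α,11α-dihydroxy-15-oxoprosta-5Z,13E-dienoic acid | CCCCCC(=O)/C=C/[C@@H]1[C@@H](C/C=C\CCCC(=O)O)[C@@H](O)C[C@H]1O | target

**Step count and risks**

Total step count: 3. Longest linear sequence: 3 steps (1 → 4 → 5 → 6).

Steps most likely to fail, riskiest first:

Step 1. The synthase inactivates itself as it turns over, which may stop conversion early. The endoperoxide may also decay during incubation, acidification and cold chromatography, by isomerization of the O–O bridge to hydroxy ketones and by cleavage of the bicycle. Incomplete peroxidase turnover would leave hydroperoxide beside alcohol. The fallback merges oxygenation and O–O reduction in one pot so that no endoperoxide is handled. It sets out from 1 and 2 under the incubation conditions of step 1. After the short incubation SnCl2 (divalent tin, large excess, in ethanol or dilute HCl) is added directly to the buffer at 0 °C. This is the usual way of trapping the enzymatic endoperoxides and should reduce both 3 and 4, neither isolated, to the triol acid. Extraction at pH 3.5 then returns to the route at 5. No compound outside the compound list is formed (F0).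

Step 2. When the free-acid endoperoxide is concentrated and handled, O–O reduction may lose the race against base- or surface-promoted Kornblum–DeLaMare-type isomerization and fragmentation. Removal of the phosphine oxide from a polar triol acid may also cost material. The fallback protects the carboxyl group first. It sets out from 4, whose cold ether solution is treated briefly with ethereal diazomethane at 0 °C to give prostaglandin H2 methyl ester F1, a neutral endoperoxide suited to low-temperature chromatography. Reduction of F1 with SnCl2 in ethanol at 0 °C should give prostaglandin F2α methyl ester F2, which is purified on silica as a neutral compound. Saponification with LiOH in THF/water at 20 °C returns to the route at 5.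

Step 3. The hydride abstraction may stall with the polar triol acid or, on forcing, lose chemoselectivity towards the ring carbinols; the accumulating acidic hydroquinone may also promote decomposition. The fallback replaces reliance on chemoselectivity by temporary protection. It sets out from 5, which is condensed with n-butylboronic acid (CH2Cl2, 4 Å molecular sieves, 20 to 40 °C) to give prostaglandin F2α 9,11-n-butylboronate F3, leaving only the C15 hydroxyl free. Oxidation with Dess–Martin periodinane (CH2Cl2, pyridine, 0 °C) should give 15-keto-prostaglandin F2α 9,11-n-butylboronate F4. Stirring F4 in aqueous methanol at 20 °C hydrolyses the labile boronate and returns to the route at 6.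

**Further compounds**

F0 | step 1 | none | none
F1 | step 2 | prostaglandin H2 methyl ester | CCCCC[C@H](O)/C=C/[C@@H]1[C@@H](C/C=C\CCCC(=O)OC)[C@@H]2C[C@H]1OO2
F2 | step 2 | prostaglandin F2α methyl ester | CCCCC[C@H](O)/C=C/[C@@H]1[C@@H](C/C=C\CCCC(=O)OC)[C@@H](O)C[C@H]1O
F3 | step 3 | prostaglandin F2α 9,11-n-butylboronate | CCCCC[C@H](O)/C=C/[C@@H]1[C@@H](C/C=C\CCCC(=O)O)[C@@H]2C[C@H]1OB(CCCC)O2
F4 | step 3 | 15-keto-prostaglandin F2α 9,11-n-butylboronate | CCCCCC(=O)/C=C/[C@@H]1[C@@H](C/C=C\CCCC(=O)O)[C@@H]2C[C@H]1OB(CCCC)O2
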